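**Remark on the chemistry:** the SMILES corresponds to the (4R,6R) lactone with an E alkene, in which C4–OH and C6–CH3 are cis on the ring. Because CH3 and CH2R at C6 give almost no steric bias at C4, C4 is set by a chiral catalyst, and which mirror image of the ligand gives the required face has to be fixed in a test run (both are commercial).

## Retrosynthetic overview

- The C4 hydroxyl is installed last, by copper-catalysed asymmetric conjugate borylation and oxidation of the α,β-unsaturated lactone (C3=C4).
- The only ring, the δ-lactone O1–C2–C3–C4–C5–C6, is closed by forming C4–C5 in a nickel-catalysed reductive cross-electrophile coupling between an enol triflate carbon (C4) and a primary iodide (C5), held together by the ester O1–C2.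
- Enabling feature: C4 is β to the lactone carbonyl C2, so an acetoacetate ester carries a Z enol triflate exactly at C4, cis to the tether. C5 is a CH2 on the fully substituted carbinol carbon C6, so it is available as a primary iodide from a 2,2-disubstituted epoxide and its alkylnickel has no β-hydrogen.
- C6 comes from Sharpless epoxidation of methallyl alcohol; the side chain is added by copper-catalysed Grignard opening of 2-methylglycidyl tosylate.
- The E alkene comes from alkyne hydroboration and Suzuki benzylation.

Key step: step 10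

## Route

**Step 1**
Reactants: 1 dec-9-yn-1-ol
Product: 2 10-bromodec-1-yne
Conditions: CBr4, PPh3, CH2Cl2, 0 °C to rt
Reagents that add atoms: carbon tetrabromide, BrC(Br)(Br)Br
Why: Appel bromination turns the primary alcohol into the bromide under neutral conditions that a terminal alkyne tolerates.

**Step 2**
Reactants: 2 10-bromodec-1-yne
Product: 3 (E)-2-(10-bromodec-1-en-1-yl)-4,4,5,5-tetramethyl-1,3,2-dioxaborolane
Conditions: HBpin, Cp2Zr(H)Cl (5 mol %), Et3N (10 mol %), neat, 60 °C
Reagents that add atoms: pinacolborane, [H]B1OC(C)(C)C(C)(C)O1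
Why: Zirconium-catalysed hydroboration of the terminal alkyne is a syn, anti-Markovnikov addition, so boron should end on the terminal carbon and the E geometry of the later side-chain alkene is set here, the alkyl bromide being inert to HBpin.

**Step 3**
Reactants: 3 (E)-2-(10-bromodec-1-en-1-yl)-4,4,5,5-tetramethyl-1,3,2-dioxaborolane; 4 benzyl bromide
Product: 5 (E)-(11-bromoundec-2-en-1-yl)benzene
Conditions: Pd(PPh3)4 (3 mol %), K3PO4, THF/H2O, 60 °C
Reagents that add atoms: none
Why: Suzuki–Miyaura coupling of an alkenylboronate with a benzylic bromide retains the alkene geometry, and zerovalent palladium inserts into the benzylic C–Br bond much faster than into the unactivated primary C–Br bond of 3.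

**Step 4**
Reactants: 6 2-methylprop-2-en-1-ol
Product: 8 (R)-(2-methyloxiran-2-yl)methyl 4-methylbenzenesulfonate, via (S)-2-methylglycidol 7 (not isolated)
Conditions: Ti(OiPr)4 (5 mol %), L-(+)-DIPT (6 mol %), TBHP, 4 Å MS, CH2Cl2, −20 °C; P(OMe)3; then TsCl, Et3N, DMAP (cat.), −10 °C
Reagents that add atoms: tert-butyl hydroperoxide, CC(C)(C)OO; 4-toluenesulfonyl chloride, Cc1ccc(cc1)S(=O)(=O)Cl
Why: In the Sharpless asymmetric epoxidation the titanium L-(+)-tartrate should deliver oxygen to the alkene face that gives (S)-2-methylglycidol, which sets C6 of the target, and tosylation in the same pot avoids isolating the water-soluble epoxy alcohol without touching the stereocenter (the descriptor becomes R only through the priority rules).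

**Step 5**
Reactants: 5 (E)-(11-bromoundec-2-en-1-yl)benzene; 8 (R)-(2-methyloxiran-2-yl)methyl 4-methylbenzenesulfonate
Product: 10 (R,E)-2-hydroxy-2-methyl-14-phenyltetradec-12-en-1-yl 4-methylbenzenesulfonate, via (E)-(11-phenylundec-9-en-1-yl)magnesium bromide 9 (not isolated)
Conditions: Mg, THF, rt; then CuI (10 mol %), 8, THF, −40 to −20 °C; H2O
Reagents that add atoms: none
Why: Copper-catalysed Grignard opening of the epoxide by SN2 attack at its unsubstituted CH2 should be faster at low temperature than displacement of the neopentyl-type tosylate, and the quaternary stereocenter is not a reacting center.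

**Step 6**
Reactants: 10 (R,E)-2-hydroxy-2-methyl-14-phenyltetradec-12-en-1-yl 4-methylbenzenesulfonate
Product: 11 (R)-2-methyl-2-[(E)-12-phenyldodec-10-en-1-yl]oxirane
Conditions: K2CO3, MeOH, 0 °C to rt
Reagents that add atoms: none
Why: Intramolecular Williamson-type displacement (3-exo-tet) of the primary tosylate by the tertiary alkoxide should give the 2,2-disubstituted epoxide with the stereocenter untouched.

**Step 7**
Reactants: 11 (R)-2-methyl-2-[(E)-12-phenyldodec-10-en-1-yl]oxirane
Product: 12 (R,E)-1-iodo-2-methyl-14-phenyltetradec-12-en-2-ol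
Conditions: LiI, AcOH, THF, rt
Reagents that add atoms: lithium iodide, [Li+].[I-]
Why: In this halohydrin formation by SN2 opening, buffered LiI/AcOH should direct iodide to the unsubstituted epoxide carbon C5 and leave the C6–O bond, and hence the configuration, intact.

**Step 8**
Reactants: 12 (R,E)-1-iodo-2-methyl-14-phenyltetradec-12-en-2-ol; 13 diketene
Product: 14 (R,E)-1-iodo-2-methyl-14-phenyltetradec-12-en-2-yl 3-oxobutanoate
Conditions: DMAP (5 mol %), CH2Cl2, 0 °C to rt
Reagents that add atoms: none
Why: DMAP-catalysed acetoacetylation with diketene is a standard acylation of tertiary alcohols and needs no base strong enough to close the iodohydrin back to the epoxide.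

**Step 9**
Reactants: 14 (R,E)-1-iodo-2-methyl-14-phenyltetradec-12-en-2-yl 3-oxobutanoate
Product: 15 (R,E)-1-iodo-2-methyl-14-phenyltetradec-12-en-2-yl (Z)-3-{[(trifluoromethyl)sulfonyl]oxy}but-2-enoate
Conditions: LiOTf, Et3N, Tf2O, CH2Cl2, 0 °C
Reagents that add atoms: trifluoromethanesulfonic anhydride, O=S(=O)(OS(=O)(=O)C(F)(F)F)C(F)(F)F
Why: Enol triflation of the β-keto ester through its lithium-chelated enolate (soft enolisation) should give the Z enol triflate, with OTf cis to the ester, which is the geometry the ring closure needs.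

**Step 10**
Reactants: 15 (R,E)-1-iodo-2-methyl-14-phenyltetradec-12-en-2-yl (Z)-3-{[(trifluoromethyl)sulfonyl]oxy}but-2-enoate
Product: 16 (R)-4,6-dimethyl-6-[(E)-12-phenyldodec-10-en-1-yl]-5,6-dihydro-2H-pyran-2-one
Conditions: NiBr2(dme) (10 mol %), 4,4′-di-tert-butyl-2,2′-bipyridine (12 mol %), Mn powder (3 equiv), DMA, 25 °C, 0.01 M, slow addition of 15
Reagents that add atoms: none
Why: Zerovalent nickel should insert with retention into the C4–OTf bond, the alkenylnickel is reduced to the univalent state and abstracts iodine from the tethered C5–I, and the C5 radical is recaptured at nickel so that reductive elimination from trivalent alkenyl(alkyl)nickel forms C4–C5; a radical that instead adds directly to C4 of the β-triflyloxy enoate would be reduced and lose triflate to give the same product. The closest known reaction type is the nickel-catalysed reductive cross-electrophile coupling of alkenyl triflates or halides with unactivated primary alkyl iodides, here run within one molecule. The one ring closed is the six-membered lactone O1–C2–C3–C4–C5–C6, formally a 6-endo closure at the sp2 carbon C4 through a seven-membered nickelacycle, which leaves C3=C4 endocyclic and conjugated with C2. No new stereocenter is formed and C6 is not a reacting center, so its configuration from step 4 is carried through, while C4 becomes the prochiral trigonal carbon that step 11 addresses. The step needs ring closure to win over oligomerisation and over loss of the C5 radical, which is served by high dilution, by the Z geometry that holds C4–Ni cis to the ester tether, by the gem-disubstituted C6 (Thorpe–Ingold effect) and by the absence of any β-hydrogen next to C5. Mn is chosen over Zn because it should not insert into the C–I bond and trigger β-acyloxy elimination.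

**Step 11**
Reactants: 16 (R)-4,6-dimethyl-6-[(E)-12-phenyldodec-10-en-1-yl]-5,6-dihydro-2H-pyran-2-one
Product: 18 trisphaerolide A [(4R,6R)-4-hydroxy-4,6-dimethyl-6-[(E)-12-phenyldodec-10-en-1-yl]oxan-2-one], via pinacol boronate 17 (not isolated)
Conditions: B2pin2, CuCl (5 mol %), NaOtBu (10 mol %), (R)-1-[(S)-2-(diphenylphosphino)ferrocenyl]ethyldicyclohexylphosphine or its mirror image (6 mol %; the one that gives Re-face delivery at C4), MeOH (2 equiv), THF, rt; then NaBO3·4H2O, THF/H2O, rt
Reagents that add atoms: bis(pinacolato)diboron, CC1(C)OB(OC1(C)C)B1OC(C)(C)C(C)(C)O1 (boron of 17); sodium perborate, [Na+].[O-]OB=O (oxygen of 18)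
Why: Copper-catalysed asymmetric conjugate borylation of a β,β-disubstituted unsaturated ester should give the tertiary boronate and perborate oxidation goes with retention, so C4 is set by the chiral ligand on copper (boron to the Re face of C4, cis to the C6 methyl), and any C4 epimer is a diastereomer that can be separated.

## Compound list

1 | dec-9-yn-1-ol | C#CCCCCCCCCO | starting material
2 | 10-bromodec-1-yne | C#CCCCCCCCCBr | intermediate
3 | (E)-2-(10-bromodec-1-en-1-yl)-4,4,5,5-tetramethyl-1,3,2-dioxaborolane | BrCCCCCCCC/C=C/B1OC(C)(C)C(C)(C)O1 | intermediate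
4 | benzyl bromide | BrCc1ccccc1 | starting material
5 | (E)-(11-bromoundec-2-en-1-yl)benzene | BrCCCCCCCC/C=C/Cc1ccccc1 | intermediate
6 | 2-methylprop-2-en-1-ol | CC(=C)CO | starting material
7 | (S)-2-methylglycidol, (S)-(2-methyloxiran-2-yl)methanol | C[C@]1(CO)CO1 | intermediate (not isolated)
8 | (R)-(2-methyloxiran-2-yl)methyl 4-methylbenzenesulfonate | C[C@]1(COS(=O)(=O)c2ccc(C)cc2)CO1 | intermediate
9 | (E)-(11-phenylundec-9-en-1-yl)magnesium bromide | Br[Mg]CCCCCCCC/C=C/Cc1ccccc1 | intermediate (not isolated)
10 | (R,E)-2-hydroxy-2-methyl-14-phenyltetradec-12-en-1-yl 4-methylbenzenesulfonate | C[C@](O)(COS(=O)(=O)c1ccc(C)cc1)CCCCCCCCC/C=C/Cc1ccccc1 | intermediate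
11 | (R)-2-methyl-2-[(E)-12-phenyldodec-10-en-1-yl]oxirane | C[C@@]1(CCCCCCCCC/C=C/Cc2ccccc2)CO1 | intermediate
12 | (R,E)-1-iodo-2-methyl-14-phenyltetradec-12-en-2-ol | C[C@](O)(CI)CCCCCCCCC/C=C/Cc1ccccc1 | intermediate
13 | diketene, 4-methylideneoxetan-2-one | C=C1CC(=O)O1 | starting material
14 | (R,E)-1-iodo-2-methyl-14-phenyltetradec-12-en-2-yl 3-oxobutanoate | CC(=O)CC(=O)O[C@@](C)(CI)CCCCCCCCC/C=C/Cc1ccccc1 | intermediate
15 | (R,E)-1-iodo-2-methyl-14-phenyltetradec-12-en-2-yl (Z)-3-{[(trifluoromethyl)sulfonyl]oxy}but-2-enoate | C/C(OS(=O)(=O)C(F)(F)F)=C/C(=O)O[C@@](C)(CI)CCCCCCCCC/C=C/Cc1ccccc1 | intermediate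
16 | (R)-4,6-dimethyl-6-[(E)-12-phenyldodec-10-en-1-yl]-5,6-dihydro-2H-pyran-2-one | CC1=CC(=O)O[C@](C)(CCCCCCCCC/C=C/Cc2ccccc2)C1 | intermediate
17 | (4S,6R)-4,6-dimethyl-6-[(E)-12-phenyldodec-10-en-1-yl]-4-(4,4,5,5-tetramethyl-1,3,2-dioxaborolan-2-yl)oxan-2-one | C[C@]1(B2OC(C)(C)C(C)(C)O2)CC(=O)O[C@](C)(CCCCCCCCC/C=C/Cc3ccccc3)C1 | intermediate (not isolated)
18 | trisphaerolide A, (4R,6R)-4-hydroxy-4,6-dimethyl-6-[(E)-12-phenyldodec-10-en-1-yl]oxan-2-one | C[C@]1(O)CC(=O)O[C@](C)(CCCCCCCCC/C=C/Cc2ccccc2)C1 | target

## Step count and risks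

Total step count: 11. Longest linear sequence: 10 steps (steps 1, 2, 3, 5, 6, 7, 8, 9, 10, 11, from dec-9-yn-1-ol).

**Step 10 (ring closure).** Intermolecular coupling may outrun ring closure and give oligomers, or the C5 radical may be lost by hydrogen abstraction or by a 1,2-acyloxy shift before nickel captures it. The fallback sets out from 11 and comes back at 16, and closes the ring by lactonisation instead. Lithiated methyl propiolate (nBuLi, THF, −78 °C) with BF3·OEt2 should open epoxide 11 at its CH2 to give methyl (5R,15E)-5-hydroxy-5-methyl-17-phenylheptadec-15-en-2-ynoate F1. Syn addition of Me2CuLi (THF, −78 °C) to the ynoate puts the methyl group on C4 and leaves the C5 arm cis to the ester, so that the tertiary alkoxide should lactonise on warming with AcOH to 16.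

**Step 11 (C4 stereocenter).** Facial selectivity of the boryl transfer may be poor if the catalyst does not control the trigonal C4 well, and alkoxide may open the lactone. The fallback sets out from 16 and comes back at 18, and uses an epoxidation whose sense follows the Sharpless mnemonic.
- iBu2AlH (CH2Cl2, −78 to 0 °C) should reduce 16 to (2Z,5R,15E)-3,5-dimethyl-17-phenylheptadeca-2,15-diene-1,5-diol F2.
- Sharpless epoxidation of this Z allylic alcohol (Ti(OiPr)4, L-(+)-DIPT, TBHP, 4 Å MS, CH2Cl2, −20 °C) should give (2R,12E)-1-[(2R,3S)-3-(hydroxymethyl)-2-methyloxiran-2-yl]-2-methyl-14-phenyltetradec-12-en-2-ol F3.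
- NaAlH2(OCH2CH2OMe)2 (THF, 0 °C) should deliver hydride to the epoxide carbon next to the CH2OH group and give (3S,5R,15E)-3,5-dimethyl-17-phenylheptadec-15-ene-1,3,5-triol F4.
- TEMPO (cat.) and PhI(OAc)2 (CH2Cl2, rt) should oxidise the primary alcohol through the six-membered lactol to 18.

**Step 9 (enol triflate).** The Z geometry may erode, or triflate may be eliminated under the basic triflation, and only the Z isomer can close the ring. The fallback sets out from 12 and comes back at 16. Commercial but-2-ynoic acid with NaI in AcOH (115 °C) should add HI in anti fashion to give (Z)-3-iodobut-2-enoic acid F5. Steglich esterification with 12 (DCC, DMAP, CH2Cl2) should give (2R,12E)-1-iodo-2-methyl-14-phenyltetradec-12-en-2-yl (Z)-3-iodobut-2-enoate F6. F6 should close to 16 under the conditions of step 10 (NiBr2(dme), 4,4′-di-tert-butyl-2,2′-bipyridine, Mn, DMA).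

## Further compounds

F1 | step 10 | methyl (5R,15E)-5-hydroxy-5-methyl-17-phenylheptadec-15-en-2-ynoate | COC(=O)C#CC[C@](C)(O)CCCCCCCCC/C=C/Cc1ccccc1
F2 | step 11 | (2Z,5R,15E)-3,5-dimethyl-17-phenylheptadeca-2,15-diene-1,5-diol | OC/C=C(C)\C[C@](C)(O)CCCCCCCCC/C=C/Cc1ccccc1
F3 | step 11 | (2R,12E)-1-[(2R,3S)-3-(hydroxymethyl)-2-methyloxiran-2-yl]-2-methyl-14-phenyltetradec-12-en-2-ol | OC[C@@H]1O[C@]1(C)C[C@](C)(O)CCCCCCCCC/C=C/Cc1ccccc1
F4 | step 11 | (3S,5R,15E)-3,5-dimethyl-17-phenylheptadec-15-ene-1,3,5-triol | OCC[C@](C)(O)C[C@](C)(O)CCCCCCCCC/C=C/Cc1ccccc1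
F5 | step 9 | (Z)-3-iodobut-2-enoic acid | C/C(I)=C/C(=O)O
F6 | step 9 | (2R,12E)-1-iodo-2-methyl-14-phenyltetradec-12-en-2-yl (Z)-3-iodobut-2-enoate | C/C(I)=C/C(=O)O[C@@](C)(CI)CCCCCCCCC/C=C/Cc1ccccc1
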